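I decided to keep the books on the partner, the limiting reagent, because its charge is smaller than that of the starting material, and to ask which step gets it.

common to all: initiator 38 mM

| flask | starting material | partner | time | remark |
|---|---|---|---|---|
| ochre | 0.25 M | 0.225 M (fed, over 8.00 h) | 10 h | a stirred flask in which partner is dosed at a steady rate over 8.00 h without added volume, worked up at 10 h |
| red | 0.25 M | 0.225 M | 10 h | everything together in a closed stirred flask, run for 10 h |
| grey | 0.25 M (fed, over 8.00 h) | 0.225 M | 10 h | a stirred flask in which starting material is dosed at a steady rate over 8.00 h without added volume, worked up at 10 h |
| blue | 0.25 M | 0.225 M |  | a single well-mixed tank run continuously and read at steady state, 10 h in it on average |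

    initiator → 2 initiating radical (k1 = 8.9 × 10⁻⁴ min⁻¹)
    starting material + initiating radical → capped initiator + first chain carrier (k2 = 4.7 × 10⁵ M⁻¹ min⁻¹)
    partner + first chain carrier ⇌ target + second chain carrier (K3 = 0.49, k3 = 4600 M⁻¹ min⁻¹)
    starting material + second chain carrier → released group + first chain carrier (k4 = 9900 M⁻¹ min⁻¹)
    2 second chain carrier → ended chains (k5 = 3.8 × 10⁶ M⁻¹ s⁻¹)
    2 partner → homo dimer (k6 = 0.089 M⁻¹ min⁻¹)

- for a step with 2 of a species take k times the square, and two of it per event
- the stated concentrations are those of everything mixed, before any reaction; amounts are the same in each set-up
- the feed brings no volume worth counting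
- run time (ochre): 10 h

* order of the set-ups by the amount of target at the outlet or at the end, in percent of the starting material put in, highest first (ochre / red / grey / blue)
* amount of target at the outlet or at the end, in percent of the starting material put in, ochre
* amount of target at the outlet or at the end, in percent of the starting material put in, red
* amount of target at the outlet or at the end, in percent of the starting material put in, grey
* amount of target at the outlet or at the end, in percent of the starting material put in, blue

The two chain carriers together are made by the initiator and lost by ending, so I balanced these two:

c(second chain carrier) = √(8.9 × 10⁻⁴ min⁻¹ × 38 mM / 3.8 × 10⁶ M⁻¹ s⁻¹) = 3.85 × 10⁻⁷ M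

Each turn of the chain makes one target, so the starting material is pulled at 0.00381 min⁻¹, and at full charge the chain makes target at 9.53 × 10⁻⁴ M min⁻¹.

I then reached ochre by two ways:

by the charges: 90.0 %
by the chain's pull over the run: 89.9 %

These come from different things and agree. In ochre the dose of 4.69 × 10⁻⁴ M min⁻¹ is slower than the chain, so I expected the partner to stay low and put ochre near that figure.

In red the two ways cheat. The pull supposes that the partner lasts the run, but its first half-life by dimerising is 25.0 min, shorter than the run. The charges suppose that homo dimer takes none. So I set the chain's rate equal to the dimerising rate, which gives the even level, the partner concentration at which chain and dimerising use partner equally fast: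

c(partner) = √(9.53 × 10⁻⁴ M min⁻¹ / (2 × 0.089 M⁻¹ min⁻¹)) = 0.0732 M

Red starts 3.07 times above it. I took the target made in red to be about the even level, which is 29.3 % of the starting material. For grey, where the partner stands in the flask from the start, half the charge would be too much, so I took the starting material fed in the first 2.08 h, by when dimerising alone brings the partner down to 0.0375 M. That feed is 0.0650 M, which gave an even level of 0.0373 M and so 14.9 %. For blue, with the initiator at charge strength, the tank formula gave 69.6 %.

The forecast differed from me on ochre, red and grey: ochre > blue > red > grey, with ochre 72 %, red 34 %, grey 18 % and blue 68 %, on the ground that “whatever keeps free partner low wins”.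

The simulation gave ochre > blue > red > grey: ochre 89.2 %, red 36.1 %, grey 17.3 %, blue 68.6 %.

Ochre stood 17 percentage points above the forecast. I carried the even level to the neighbour of grey charged with 0.42 M of starting material. The same 2.08 h of feed brings 0.109 M there, which gave an even level of 0.0484 M, or 11.5 % of its charge, against 14.9 % reckoned for grey, where the flask gave 17.3 %. That neighbour flask gave 11.7 %.

The rate constants were set for the occasion; the rest is arithmetic.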